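**Strategy.** The 2,3-dihydro-1,4-benzodioxine ring is disconnected at C2–C3, the bond between its two benzylic, oxygen-bearing carbons. The key step exploits that the unit O1–C2–C3–O4 is a catechol acetal (O1–C2–O4) with one carbon, C3, inserted into the C2–O4 bond. The precursor is therefore a five-membered 2-aryl-1,3-benzodioxole (5) plus an aryl carbene. A chiral dirhodium carbene adds to the acetal oxygen meta to the ester; the oxonium ylide opens to an oxocarbenium ion and recloses through C2–C3, expanding dioxole to dioxane and setting both trans stereocentres in one operation. Olefination and desilylation finish the synthesis.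

Key step: step 5

Conventions: TBS = tert-butyldimethylsilyl, TBSO = tert-butyldimethylsilyloxy. In the dihydrobenzodioxine, O1 is para to C6 and bonded to C2 (3,4-dioxygenated aryl); O4 is bonded to C3 (3,5-dioxygenated aryl). In benzodioxole 5, O1 is para and O3 meta to the ester at C5; O3 of 5 becomes O4 of 11.

Assumption: the absolute sense of induction of a chiral dirhodium tetracarboxylate in this ring expansion cannot be assigned in advance; the route is written for the enantiomer of Rh2(PTAD)4 that proves to favour the 3S centre.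

Step 1
Reactants: 1 3,4-dihydroxybenzaldehyde
Product: 2 3,4-bis(TBSO)benzaldehyde
Conditions: TBSCl (2.3 equiv), imidazole, DMF, 0 °C → rt
Reagents that add atoms: tert-butyldimethylsilyl chloride, CC(C)(C)[Si](C)(C)Cl
Why: Imidazole-promoted O-silylation of both phenols; no stereocenter is formed.

Step 2
Reactants: 2 3,4-bis(TBSO)benzaldehyde; 3 methyl 3,4-dihydroxybenzoate
Product: 5 methyl 2-[3,4-bis(TBSO)phenyl]-1,3-benzodioxole-5-carboxylate (racemic), via dimethyl acetal 4 (not isolated)
Conditions: HC(OMe)3, PPTS (cat.), MeOH, rt, evaporate; then 3, PPTS (cat.), toluene, 110 °C, 5 Å MS (Soxhlet)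
Reagents that add atoms: none
Why: Acid-catalysed transacetalisation: trimethyl orthoformate converts 2 into acetal 4, whose electron-rich aryl group stabilises the oxocarbenium ion that the ester-deactivated catechol 3 captures twice while methanol is removed; the acetal carbon forms racemic, which is without consequence because it is planarised in step 5.

Step 3
Reactants: 6 3,5-dihydroxybenzaldehyde
Product: 7 3,5-bis(TBSO)benzaldehyde
Conditions: TBSCl (2.3 equiv), imidazole, DMF, 0 °C → rt
Reagents that add atoms: tert-butyldimethylsilyl chloride, CC(C)(C)[Si](C)(C)Cl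
Why: Imidazole-promoted O-silylation of both phenols.

Step 4
Reactants: 7 3,5-bis(TBSO)benzaldehyde
Product: 8 N'-[(E)-[3,5-bis(TBSO)phenyl]methylidene]-2-(trifluoromethyl)benzenesulfonohydrazide
Conditions: 2-(trifluoromethyl)benzenesulfonohydrazide (1.05 equiv), MeOH/CH2Cl2, rt
Reagents that add atoms: 2-(trifluoromethyl)benzenesulfonohydrazide, NNS(=O)(=O)c1ccccc1C(F)(F)F
Why: Condensation of the aldehyde with the sulfonyl hydrazide gives the (E)-hydrazone, a bench-stable diazo precursor that fragments under mild base at low temperature (Bamford–Stevens type).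

Step 5
Reactants: 5 methyl 2-[3,4-bis(TBSO)phenyl]-1,3-benzodioxole-5-carboxylate; 8 sulfonylhydrazone of 3,5-bis(TBSO)benzaldehyde
Product: 11 methyl (2S,3S)-2-[3,4-bis(TBSO)phenyl]-3-[3,5-bis(TBSO)phenyl]-2,3-dihydro-1,4-benzodioxine-6-carboxylate, via aryldiazomethane 9 (not isolated), via oxonium ylide 10 (not isolated)
Conditions: 8 (2.5 equiv, in portions), NaH (3 equiv), Rh2(PTAD)4 [dirhodium tetrakis((1-adamantyl)(N-phthalimido)acetate)] (2 mol%, using the enantiomer that gives 3S), 4 Å MS, CH2Cl2, −40 → 0 °C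
Reagents that add atoms: none
Why: Proposed new method: NaH converts 8 into diazo compound 9, which the dirhodium tetracarboxylate turns into a donor carbene; O3 of 5 captures it to give the rhodium-associated oxonium ylide 10, whose O3–C2 acetal bond ionises at once to an oxocarbenium ion stabilised by O1 and the 3,4-disiloxyphenyl group, and the rhodium-bound benzylic carbon then attacks this ion to form C2–C3 (net [1,2]-Stevens shift). The closest known reaction type is the metal-carbene ring expansion of 1,3-dioxolanes to 1,4-dioxanes and of oxetanes to tetrahydrofurans through oxonium ylides, which has been run enantioselectively with chiral copper and dirhodium catalysts; here it is extended to a catechol acetal and an aryl (donor) carbene. The six-membered dioxane ring closes in a 6-endo-trig mode (five-to-six ring expansion). C3 is set by the chiral carboxylate ligands, which fix the carbene face that O3 attacks while the metal stays on carbon until the C–C bond forms; C2 is set relative to C3 by a chair-like closure with both aryl groups pseudo-equatorial (trans), and the racemic acetal centre of 5 is erased in the planar oxocarbenium ion, so both enantiomers of 5 converge. The step needs O3 over O1 selectivity, secured by the para ester that ties up the lone pair of O1 and leaves O3 the more nucleophilic oxygen, and ylide formation over carbene dimerisation, secured by slow release of 9 at low temperature.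

Step 6
Reactants: 11 methyl (2S,3S)-2,3-diaryl-2,3-dihydro-1,4-benzodioxine-6-carboxylate
Product: 12 [(2S,3S)-2-[3,4-bis(TBSO)phenyl]-3-[3,5-bis(TBSO)phenyl]-2,3-dihydro-1,4-benzodioxin-6-yl]methanol
Conditions: diisobutylaluminium hydride (2.5 equiv), CH2Cl2, −78 °C; aq. potassium sodium tartrate
Reagents that add atoms: none
Why: Hydride reduction of the aryl methyl ester to the benzylic alcohol; the aryl silyl ethers, the benzylic ring ethers and both stereocenters are untouched at low temperature.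

Step 7
Reactants: 12 benzylic alcohol
Product: 13 (2S,3S)-2-[3,4-bis(TBSO)phenyl]-3-[3,5-bis(TBSO)phenyl]-2,3-dihydro-1,4-benzodioxine-6-carbaldehyde
Conditions: MnO2 (activated, excess), CH2Cl2, rt
Reagents that add atoms: none
Why: MnO2 oxidises the benzylic alcohol selectively to the aldehyde under neutral conditions without over-oxidation.

Step 8
Reactants: 7 3,5-bis(TBSO)benzaldehyde
Product: 14 [3,5-bis(TBSO)phenyl]methanol
Conditions: NaBH4, THF/MeOH, 0 °C
Reagents that add atoms: none
Why: Borohydride reduction of the aldehyde to the benzylic alcohol.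

Step 9
Reactants: 14 [3,5-bis(TBSO)phenyl]methanol
Product: 15 3,5-bis(TBSO)benzyl bromide
Conditions: CBr4, PPh3, CH2Cl2, 0 °C
Reagents that add atoms: carbon tetrabromide, BrC(Br)(Br)Br
Why: Appel reaction converts the benzylic alcohol into the bromide under neutral conditions that spare the aryl silyl ethers.

Step 10
Reactants: 15 3,5-bis(TBSO)benzyl bromide
Product: 16 diethyl [3,5-bis(TBSO)benzyl]phosphonate
Conditions: P(OEt)3 (neat), 130 °C
Reagents that add atoms: triethyl phosphite, CCOP(OCC)OCC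
Why: Michaelis–Arbuzov reaction of the benzylic bromide with triethyl phosphite; bromoethane distils off.

Step 11
Reactants: 13 dihydrobenzodioxine-6-carbaldehyde; 16 diethyl [3,5-bis(TBSO)benzyl]phosphonate
Product: 17 hexakis-TBS ether of the target, (2S,3S)-2-[3,4-bis(TBSO)phenyl]-3-[3,5-bis(TBSO)phenyl]-6-[(E)-2-[3,5-bis(TBSO)phenyl]ethenyl]-2,3-dihydro-1,4-benzodioxine
Conditions: 16 (1.3 equiv), NaN(SiMe3)2 (1.3 equiv), THF, 0 °C; then 13, 0 °C → rt
Reagents that add atoms: none
Why: Horner–Wadsworth–Emmons olefination of a benzylphosphonate anion with an aryl aldehyde gives the (E)-stilbene; the non-nucleophilic amide base spares the aryl silyl ethers and does not deprotonate C2–H or C3–H.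

Step 12
Reactants: 17 hexakis-TBS ether
Product: 18 4-[(2S,3S)-3-(3,5-dihydroxyphenyl)-6-[(E)-2-(3,5-dihydroxyphenyl)ethenyl]-2,3-dihydro-1,4-benzodioxin-2-yl]benzene-1,2-diol (CNP0419909.1)
Conditions: Bu4NF (7 equiv), AcOH (7 equiv), THF, 0 °C → rt, argon
Reagents that add atoms: none
Why: Fluoride cleaves all six aryl silyl ethers, while the acetic acid buffer keeps the liberated phenols protonated so that the 4-hydroxyl of the C2 aryl group cannot open the dioxane ring through a p-quinone methide; the stilbene and both stereocenters remain intact.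

**Compound list**

1 | 3,4-dihydroxybenzaldehyde | O=Cc1ccc(O)c(O)c1 | starting material
2 | 3,4-bis(TBSO)benzaldehyde | O=Cc1ccc(O[Si](C)(C)C(C)(C)C)c(O[Si](C)(C)C(C)(C)C)c1 | intermediate
3 | methyl 3,4-dihydroxybenzoate | COC(=O)c1ccc(O)c(O)c1 | starting material
4 | 3,4-bis(TBSO)benzaldehyde dimethyl acetal | COC(OC)c1ccc(O[Si](C)(C)C(C)(C)C)c(O[Si](C)(C)C(C)(C)C)c1 | intermediate
5 | methyl 2-[3,4-bis(TBSO)phenyl]-1,3-benzodioxole-5-carboxylate (racemic) | COC(=O)c1ccc2OC(c3ccc(O[Si](C)(C)C(C)(C)C)c(O[Si](C)(C)C(C)(C)C)c3)Oc2c1 | intermediate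
6 | 3,5-dihydroxybenzaldehyde | O=Cc1cc(O)cc(O)c1 | starting material
7 | 3,5-bis(TBSO)benzaldehyde | O=Cc1cc(O[Si](C)(C)C(C)(C)C)cc(O[Si](C)(C)C(C)(C)C)c1 | intermediate
8 | N'-[(E)-[3,5-bis(TBSO)phenyl]methylidene]-2-(trifluoromethyl)benzenesulfonohydrazide | FC(F)(F)c1ccccc1S(=O)(=O)N/N=C/c1cc(O[Si](C)(C)C(C)(C)C)cc(O[Si](C)(C)C(C)(C)C)c1 | intermediate
9 | [3,5-bis(TBSO)phenyl]diazomethane | [N-]=[N+]=Cc1cc(O[Si](C)(C)C(C)(C)C)cc(O[Si](C)(C)C(C)(C)C)c1 | intermediate
10 | oxonium ylide at O3 of 5 (drawn metal-free) | COC(=O)c1ccc2OC(c3ccc(O[Si](C)(C)C(C)(C)C)c(O[Si](C)(C)C(C)(C)C)c3)[O+]([CH-]c3cc(O[Si](C)(C)C(C)(C)C)cc(O[Si](C)(C)C(C)(C)C)c3)c2c1 | intermediate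
11 | methyl (2S,3S)-2-[3,4-bis(TBSO)phenyl]-3-[3,5-bis(TBSO)phenyl]-2,3-dihydro-1,4-benzodioxine-6-carboxylate | COC(=O)c1ccc2c(c1)O[C@@H](c1cc(O[Si](C)(C)C(C)(C)C)cc(O[Si](C)(C)C(C)(C)C)c1)[C@H](c1ccc(O[Si](C)(C)C(C)(C)C)c(O[Si](C)(C)C(C)(C)C)c1)O2 | intermediate
12 | [(2S,3S)-2-[3,4-bis(TBSO)phenyl]-3-[3,5-bis(TBSO)phenyl]-2,3-dihydro-1,4-benzodioxin-6-yl]methanol | OCc1ccc2c(c1)O[C@@H](c1cc(O[Si](C)(C)C(C)(C)C)cc(O[Si](C)(C)C(C)(C)C)c1)[C@H](c1ccc(O[Si](C)(C)C(C)(C)C)c(O[Si](C)(C)C(C)(C)C)c1)O2 | intermediate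
13 | (2S,3S)-2-[3,4-bis(TBSO)phenyl]-3-[3,5-bis(TBSO)phenyl]-2,3-dihydro-1,4-benzodioxine-6-carbaldehyde | O=Cc1ccc2c(c1)O[C@@H](c1cc(O[Si](C)(C)C(C)(C)C)cc(O[Si](C)(C)C(C)(C)C)c1)[C@H](c1ccc(O[Si](C)(C)C(C)(C)C)c(O[Si](C)(C)C(C)(C)C)c1)O2 | intermediate
14 | [3,5-bis(TBSO)phenyl]methanol | OCc1cc(O[Si](C)(C)C(C)(C)C)cc(O[Si](C)(C)C(C)(C)C)c1 | intermediate
15 | 3,5-bis(TBSO)benzyl bromide | BrCc1cc(O[Si](C)(C)C(C)(C)C)cc(O[Si](C)(C)C(C)(C)C)c1 | intermediate
16 | diethyl [3,5-bis(TBSO)benzyl]phosphonate | CCOP(=O)(OCC)Cc1cc(O[Si](C)(C)C(C)(C)C)cc(O[Si](C)(C)C(C)(C)C)c1 | intermediate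
17 | (2S,3S)-2-[3,4-bis(TBSO)phenyl]-3-[3,5-bis(TBSO)phenyl]-6-[(E)-2-[3,5-bis(TBSO)phenyl]ethenyl]-2,3-dihydro-1,4-benzodioxine | CC(C)(C)[Si](C)(C)Oc1cc(O[Si](C)(C)C(C)(C)C)cc(/C=C/c2ccc3c(c2)O[C@@H](c2cc(O[Si](C)(C)C(C)(C)C)cc(O[Si](C)(C)C(C)(C)C)c2)[C@H](c2ccc(O[Si](C)(C)C(C)(C)C)c(O[Si](C)(C)C(C)(C)C)c2)O3)c1 | intermediate
18 | 4-[(2S,3S)-3-(3,5-dihydroxyphenyl)-6-[(E)-2-(3,5-dihydroxyphenyl)ethenyl]-2,3-dihydro-1,4-benzodioxin-2-yl]benzene-1,2-diol | Oc1cc(O)cc(/C=C/c2ccc3c(c2)O[C@@H](c2cc(O)cc(O)c2)[C@H](c2ccc(O)c(O)c2)O3)c1 | target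

**Totals.** Total step count: 12. Longest linear sequence: 7 steps (1, 2, 5, 6, 7, 11, 12).

**Steps most likely to fail**

Step 5 (Proposed new method). What may go wrong: capture of the carbene by the wrong acetal oxygen (O1) or by a second molecule of the diazo compound, loss of rhodium from the ylide before the C–C bond forms (erosion of enantioselectivity), and closure to the cis ring. The fallback uses known chemistry, closes the ring through O4–C3 instead, sets out from 2 and 16 and returns at 11. Horner–Wadsworth–Emmons olefination of 2 with the anion of 16 (NaN(SiMe3)2, THF) should give (E)-1-[3,4-bis(TBSO)phenyl]-2-[3,5-bis(TBSO)phenyl]ethene F1. Shi epoxidation (D-fructose-derived ketone catalyst, KHSO5, K2CO3 buffer, MeCN/dimethoxymethane/H2O, 0 °C) should give (2R,3R)-2-[3,4-bis(TBSO)phenyl]-3-[3,5-bis(TBSO)phenyl]oxirane F2. The 4-phenoxide of 3 (K2CO3, DMF, 40 °C; the hydroxyl para to the ester is the more acidic) should open F2 with inversion at the carbon carrying the 3,4-bis(TBSO)phenyl group, the better stabilised benzylic position. This gives methyl 4-[(1S,2R)-1-[3,4-bis(TBSO)phenyl]-2-[3,5-bis(TBSO)phenyl]-2-hydroxyethoxy]-3-hydroxybenzoate F3. Intramolecular Mitsunobu etherification (PPh3, DIAD, THF, 0 °C) of the remaining phenol onto the carbinol carbon, with inversion, should close the dioxane ring and give 11.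

Step 2. What may go wrong: incomplete exchange of the second methoxy group by the poorly nucleophilic, ester-deactivated catechol, and acid-induced loss of aryl silyl ethers at reflux. The fallback sets out from 3 and returns at 5. Silylation of 3 (Me3SiCl, Et3N, CH2Cl2) should give methyl 3,4-bis(trimethylsilyloxy)benzoate F4. Condensation of F4 with aldehyde 2 under Noyori acetalisation conditions (Me3SiOTf cat., CH2Cl2, −78 °C) should give 5, driven by formation of hexamethyldisiloxane and free of hot acid and methanol.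

Step 12. What may go wrong: opening of the C2–O1 bond through a p-quinone methide once the 4-hydroxyl of the C2 aryl group is deprotonated by basic fluoride, and air oxidation of the free catechol during isolation. The fallback sets out from 17 and returns at 18. CsF/Ac2O in DMF should exchange each silyl ether directly for an acetate, so that no phenoxide accumulates, giving 4-[(2S,3S)-3-(3,5-diacetoxyphenyl)-6-[(E)-2-(3,5-diacetoxyphenyl)ethenyl]-2,3-dihydro-1,4-benzodioxin-2-yl]-1,2-phenylene diacetate F5. After purification, neutral deacetylation (ammonium acetate, aq. MeOH, rt, argon) should give 18.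

**Further compounds**

F1 | step 5 | (E)-1-[3,4-bis(TBSO)phenyl]-2-[3,5-bis(TBSO)phenyl]ethene | CC(C)(C)[Si](C)(C)Oc1cc(O[Si](C)(C)C(C)(C)C)cc(/C=C/c2ccc(O[Si](C)(C)C(C)(C)C)c(O[Si](C)(C)C(C)(C)C)c2)c1
F2 | step 5 | (2R,3R)-2-[3,4-bis(TBSO)phenyl]-3-[3,5-bis(TBSO)phenyl]oxirane | O1[C@H](c2cc(O[Si](C)(C)C(C)(C)C)cc(O[Si](C)(C)C(C)(C)C)c2)[C@H]1c1ccc(O[Si](C)(C)C(C)(C)C)c(O[Si](C)(C)C(C)(C)C)c1
F3 | step 5 | methyl 4-[(1S,2R)-1-[3,4-bis(TBSO)phenyl]-2-[3,5-bis(TBSO)phenyl]-2-hydroxyethoxy]-3-hydroxybenzoate | O[C@H](c1cc(O[Si](C)(C)C(C)(C)C)cc(O[Si](C)(C)C(C)(C)C)c1)[C@H](c1ccc(O[Si](C)(C)C(C)(C)C)c(O[Si](C)(C)C(C)(C)C)c1)Oc1ccc(C(=O)OC)cc1O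
F4 | step 2 | methyl 3,4-bis(trimethylsilyloxy)benzoate | COC(=O)c1ccc(O[Si](C)(C)C)c(O[Si](C)(C)C)c1
F5 | step 12 | 4-[(2S,3S)-3-(3,5-diacetoxyphenyl)-6-[(E)-2-(3,5-diacetoxyphenyl)ethenyl]-2,3-dihydro-1,4-benzodioxin-2-yl]-1,2-phenylene diacetate | CC(=O)Oc1cc(OC(C)=O)cc(/C=C/c2ccc3c(c2)O[C@@H](c2cc(OC(C)=O)cc(OC(C)=O)c2)[C@H](c2ccc(OC(C)=O)c(OC(C)=O)c2)O3)c1
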